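## Retrosynthetic overview

1. Feature: in seven-membered ring B (C5–C10 plus C1) the ester oxygen on C6 and the epoxide carbon C9 are 1,4-related. With both taken back to ketones, C7 and C8 are each α to a carbonyl group and have the same donor polarity. The C7–C8 bond is therefore cut as an oxidative union of two enolates, from a C6 methyl ketone and a C9 ethyl ketone carried on ring A (C1–C5).
2. Ring A is closed through the C5–C1 bond by an intramolecular Michael addition. The open chain comes from (S)-terpinen-4-ol (C4 from the chiral pool) by ozonolysis, olefination of the methyl ketone, and methyl addition/oxidation at the aldehyde.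
3. After ring B: the C4 hydroxyl directs hydride to C6, the C9 ketone becomes the C8=C9 alkene through its thermodynamic enol triflate, the C6 hydroxyl directs epoxidation, and the veratrate is put on last.
4. Order of ring formation: ring A (step 8), ring B (step 9), oxirane (step 15).

Key step: step 9

Remark: β means the face of the bicycle that carries the C1 methyl group and α the opposite face; the two C8 epimers formed in step 9 are carried on together, because C8 becomes trigonal in step 12.

## Route

Step 1
Reactants: 1 (S)-(+)-terpinen-4-ol
Product: 2 (S)-terpinen-4-ol triethylsilyl ether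
Conditions: Et3SiOTf, 2,6-lutidine, CH2Cl2, 0 °C
Reagents that add atoms: triethylsilyl trifluoromethanesulfonate, CC[Si](CC)(CC)OS(=O)(=O)C(F)(F)F
Why: O-silylation of a hindered tertiary alcohol with a silyl triflate and a hindered pyridine base is standard and leaves the carbinol stereocentre (later C4) untouched.

Step 2
Reactants: 2 (S)-terpinen-4-ol triethylsilyl ether
Product: 5 keto acetal (S)-7,7-dimethoxy-5-isopropyl-5-(triethylsilyloxy)heptan-2-one, via ozonide 3 (not isolated), via keto aldehyde 4 (not isolated)
Conditions: O3, CH2Cl2, −78 °C; PPh3, −78 °C → rt; then HC(OMe)3, MeOH, CeCl3·7H2O (cat.), rt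
Reagents that add atoms: ozone, O=[O+][O-]; methanol, CO; trimethyl orthoformate, COC(OC)OC
Why: Ozonolysis with reductive work-up cleaves the ring alkene to a methyl ketone and an aldehyde, and the mild CeCl3-catalysed acetalisation masks only the aldehyde while sparing the silyl ether and the C4 stereocentre.

Step 3
Reactants: 5 keto acetal; 6 diethyl [2-(methoxy(methyl)amino)-2-oxoethyl]phosphonate
Product: 8 (S,E)-8,8-dimethoxy-N-methoxy-N,3-dimethyl-6-isopropyl-6-(triethylsilyloxy)oct-2-enamide, via sodium phosphonate anion 7 (not isolated)
Conditions: NaH, THF, 0 °C → reflux; (E) isomer separated by chromatography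
Reagents that add atoms: none
Why: Horner–Wadsworth–Emmons olefination of the unhindered methyl ketone with an amide-stabilised phosphonate anion, which adds to ketones where a β-keto phosphonate would not, should give mainly the (E)-alkene with the chain trans to the carbonyl group.

Step 4
Reactants: 8 unsaturated Weinreb amide
Product: 9 (S,E)-10,10-dimethoxy-5-methyl-8-isopropyl-8-(triethylsilyloxy)dec-4-en-3-one
Conditions: EtMgBr, THF, 0 °C
Reagents that add atoms: ethylmagnesium bromide, CC[Mg]Br
Why: Weinreb ketone synthesis, in which the chelated tetrahedral adduct survives until work-up so that the Grignard reagent adds once and the hindered β-carbon is not attacked.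

Step 5
Reactants: 9 enone acetal
Product: 10 (S,E)-3-isopropyl-6-methyl-8-oxo-3-(triethylsilyloxy)dec-6-enal
Conditions: PPTS, acetone/H2O, 40 °C
Reagents that add atoms: water, O
Why: Mild acid hydrolysis of a dimethyl acetal, under which the tertiary triethylsilyl ether and the enone should survive.

Step 6
Reactants: 10 enone aldehyde
Product: 11 (E)-10-hydroxy-5-methyl-8-isopropyl-8-(triethylsilyloxy)undec-4-en-3-one (both C10 carbinol epimers)
Conditions: MeTi(OiPr)3, THF, −30 → 0 °C
Reagents that add atoms: methyltitanium triisopropoxide, C[Ti](OC(C)C)(OC(C)C)OC(C)C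
Why: Chemoselective carbonyl addition, since the alkyltitanium reagent adds to aldehydes far faster than to enones; the new carbinol centre forms as a mixture that step 7 removes.

Step 7
Reactants: 11 enone alcohol
Product: 12 (S,E)-5-methyl-8-isopropyl-8-(triethylsilyloxy)undec-4-ene-3,10-dione
Conditions: Dess–Martin periodinane, CH2Cl2, rt
Reagents that add atoms: none
Why: Dess–Martin oxidation of the secondary alcohol under non-basic conditions avoids silyl migration to the neighbouring oxygen and β-elimination of the silyloxy group.

Step 8
Reactants: 12 enone methyl ketone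
Product: 13 cyclopentane diketone (C5 acetyl and C1 methyl and C4 triethylsilyloxy on one face; 2-oxobutyl and isopropyl on the other)
Conditions: KOtBu (0.2 equiv), tBuOH/THF, −20 → 0 °C
Reagents that add atoms: none
Why: Intramolecular Michael addition (5-exo-trig) of the C5 enolate to the β,β-disubstituted enone closes ring A; C5 is epimerisable and should settle with the acetyl group cis to the C4 oxygen and trans to isopropyl, while C1 is set because the allylic-strain-minimised enolate (silyloxy group in the enolate plane, isopropyl anti) should add through an open potassium-enolate transition state that keeps the acylvinyl arm of the (E)-enone away from the enolate, placing C10 trans and the methyl group cis to the acetyl group (the catalytic base and low temperature are meant to stop the product from closing further by aldol addition).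

Step 9
Reactants: 13 cyclopentane diketone
Product: 15 trans-fused bicyclic 6,9-diketone (C8 methyl as both epimers; C4 triethylsilyl ether), via dilithium bis-enolate 14 (not isolated)
Conditions: LiN(iPr)2 (2.3 equiv), THF, −78 °C, 13 added slowly to the base; then Cu(O2CCH(Et)nBu)2 (copper bis(2-ethylhexanoate), 2.2 equiv), THF, −78 → 0 °C, about 0.005 M
Reagents that add atoms: none
Why: Proposed new method: double kinetic deprotonation gives bis-enolate 14 (C7 on the methyl ketone, C8 on the ethyl ketone); one-electron oxidation of one enolate by divalent copper gives an α-keto radical that attacks the other enolate carbon, and a second one-electron oxidation gives the 1,4-diketone and monovalent copper; the closest known reaction type is the intramolecular oxidative coupling of bis-enolates with divalent copper or trivalent iron salts, known for three- to six-membered rings but not for a seven-membered ring holding both carbonyl groups. Ring B closes by C7–C8 bond formation as a 7-endo-trig attack of the C7 radical on the C8=C9 enolate double bond, and the trans arrangement of the two side arms fixed in 13 gives the trans-fused bicycle. The only new stereocentre, C8, forms without control, and both epimers serve. The step needs enolisation at C7 and C8 and not at C5 or C10; C5 is a hindered methine between two fully substituted carbons and C10 is neopentyl, so the amide base should take the methyl and the ethyl CH2 protons. It also needs ring closure to outrun intermolecular coupling and aldol addition of a mono-enolate to the other ketone, which inverse addition to excess base at −78 °C and high dilution during oxidation should secure.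

Step 10
Reactants: 15 bicyclic diketone silyl ether
Product: 16 4β-hydroxy 6,9-diketone
Conditions: HF·pyridine, pyridine, THF, 0 °C → rt
Reagents that add atoms: none
Why: Fluoride cleavage of the tertiary triethylsilyl ether under buffered, weakly acidic conditions avoids the retro-aldol opening that a basic fluoride source could cause in this β-hydroxy ketone.

Step 11
Reactants: 16 hydroxy diketone
Product: 17 4β,6α-dihydroxy 9-ketone
Conditions: Me4NBH(OAc)3, MeCN/AcOH, −20 °C → rt
Reagents that add atoms: none
Why: Evans–Saksena reduction, in which the C4 hydroxyl exchanges onto boron and delivers hydride intramolecularly to the β face of the C6 carbonyl, setting the 6α-alcohol; the C9 ketone has no hydroxyl within reach and is not reduced by this mild hydride.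

Step 12
Reactants: 17 diol ketone
Product: 18 4,6-bis(trimethylsilyl) ether C8=C9 trimethylsilyl enol ether
Conditions: Me3SiCl, NaI, Et3N, MeCN, rt → 40 °C
Reagents that add atoms: chlorotrimethylsilane, C[Si](C)(C)Cl
Why: Silylation with Me3SiI made in the flask under equilibrating conditions gives the thermodynamic, tetrasubstituted silyl enol ether toward the methyl-bearing C8 (which removes the C8 stereocentre) and caps both hydroxyls, which also keeps the C6 hydroxyl from closing a transannular hemiketal onto C9.

Step 13
Reactants: 18 tris-silyl compound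
Product: 20 C8=C9 enol triflate bis(trimethylsilyl) ether, via lithium enolate 19 (not isolated)
Conditions: MeLi (1.05 equiv), THF, −20 °C; then PhNTf2, −78 → 0 °C
Reagents that add atoms: N-phenylbis(trifluoromethanesulfonimide), O=S(=O)(N(c1ccccc1)S(=O)(=O)C(F)(F)F)C(F)(F)F
Why: Methyllithium cleaves the Si–O bond of the enol ether faster than those of the alkyl silyl ethers and gives the lithium enolate without loss of its regiochemistry, which is then O-sulfonylated by the triflimide.

Step 14
Reactants: 20 enol triflate
Product: 22 alkene diol (4β,6α-dihydroxy daucane with C8=C9 double bond; jaeschkeanadiol), via bis-silyl alkene 21 (not isolated)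
Conditions: Pd(OAc)2 (5 mol %), PPh3, nBu3N, HCO2H, DMF, 60 °C; then citric acid, MeOH, rt
Reagents that add atoms: none
Why: Palladium-catalysed formate reduction of an enol triflate (oxidative addition to zerovalent palladium, hydride transfer from formate, reductive elimination) gives the trisubstituted alkene without moving the double bond, and acidic methanol then removes both trimethylsilyl ethers.

Step 15
Reactants: 22 alkene diol
Product: 23 8α,9α-epoxy-4β,6α-diol
Conditions: VO(acac)2 (5 mol %), tBuOOH, CH2Cl2, 0 °C → rt
Reagents that add atoms: tert-butyl hydroperoxide, CC(C)(C)OO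
Why: Hydroxyl-directed vanadium-catalysed epoxidation of a homoallylic alcohol, in which the α-oriented C6 hydroxyl binds the metal peroxide and delivers oxygen to the α face of C8=C9, setting C8 and C9 on the face opposite the C1 methyl group.

Step 16
Reactants: 23 epoxy diol; 24 3,4-dimethoxybenzoyl chloride
Product: 25 CNP0251065.1 (6α-(3,4-dimethoxybenzoyloxy)-8α,9α-epoxy-4β-hydroxy trans-fused daucane)
Conditions: Et3N, DMAP (cat.), CH2Cl2, 0 °C → rt
Reagents that add atoms: none
Why: DMAP-catalysed acylation of the secondary C6 alcohol, with the tertiary C4 alcohol too hindered to react and the basic medium protecting the trisubstituted epoxide.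

## Compound list

1 | (S)-(+)-terpinen-4-ol | CC1=CC[C@](O)(C(C)C)CC1 | starting material
2 | (S)-terpinen-4-ol triethylsilyl ether | CC1=CC[C@](O[Si](CC)(CC)CC)(C(C)C)CC1 | intermediate
3 | secondary ozonide of 2 (1,2,4-trioxolane across the former alkene carbons; not isolated) | CC12CC[C@@](O[Si](CC)(CC)CC)(C(C)C)CC(O1)OO2 | intermediate
4 | (S)-3-isopropyl-6-oxo-3-(triethylsilyloxy)heptanal (not isolated) | CC(=O)CC[C@@](O[Si](CC)(CC)CC)(C(C)C)CC=O | intermediate
5 | (S)-7,7-dimethoxy-5-isopropyl-5-(triethylsilyloxy)heptan-2-one | CC(=O)CC[C@@](O[Si](CC)(CC)CC)(C(C)C)CC(OC)OC | intermediate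
6 | diethyl [2-(methoxy(methyl)amino)-2-oxoethyl]phosphonate | CCOP(=O)(CC(=O)N(C)OC)OCC | starting material
7 | sodium salt of the carbanion of 6 (not isolated) | [Na+].CCOP(=O)([CH-]C(=O)N(C)OC)OCC | intermediate
8 | (S,E)-8,8-dimethoxy-N-methoxy-N,3-dimethyl-6-isopropyl-6-(triethylsilyloxy)oct-2-enamide | CON(C)C(=O)/C=C(\C)CC[C@@](O[Si](CC)(CC)CC)(C(C)C)CC(OC)OC | intermediate
9 | (S,E)-10,10-dimethoxy-5-methyl-8-isopropyl-8-(triethylsilyloxy)dec-4-en-3-one | CCC(=O)/C=C(\C)CC[C@@](O[Si](CC)(CC)CC)(C(C)C)CC(OC)OC | intermediate
10 | (S,E)-3-isopropyl-6-methyl-8-oxo-3-(triethylsilyloxy)dec-6-enal | CCC(=O)/C=C(\C)CC[C@@](O[Si](CC)(CC)CC)(C(C)C)CC=O | intermediate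
11 | (E)-10-hydroxy-5-methyl-8-isopropyl-8-(triethylsilyloxy)undec-4-en-3-one, (S) at the silyloxy carbon, both carbinol epimers | CCC(=O)/C=C(\C)CC[C@@](O[Si](CC)(CC)CC)(C(C)C)CC(C)O | intermediate
12 | (S,E)-5-methyl-8-isopropyl-8-(triethylsilyloxy)undec-4-ene-3,10-dione | CCC(=O)/C=C(\C)CC[C@@](O[Si](CC)(CC)CC)(C(C)C)CC(C)=O | intermediate
13 | key-step precursor: cyclopentane with C5 acetyl, C1 methyl and C1 2-oxobutyl, C4 isopropyl and triethylsilyloxy; acetyl, C1 methyl and silyloxy on the same face | CCC(=O)C[C@@]1(C)CC[C@@](O[Si](CC)(CC)CC)(C(C)C)[C@@H]1C(C)=O | intermediate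
14 | dilithium bis-enolate of 13, enolised at C7 and C8 (not isolated) | [Li+].[Li+].CC=C([O-])C[C@@]1(C)CC[C@@](O[Si](CC)(CC)CC)(C(C)C)[C@@H]1C(=C)[O-] | intermediate
15 | key-step product: trans-fused bicyclo[5.3.0]decane 6,9-dione with C8 methyl (both epimers), C1 β-methyl, C4 α-isopropyl and β-triethylsilyloxy | O=C1CC(C)C(=O)C[C@@]2(C)CC[C@@](O[Si](CC)(CC)CC)(C(C)C)[C@H]12 | intermediate
16 | 4β-hydroxy 6,9-diketone (C8 epimers) | O=C1CC(C)C(=O)C[C@@]2(C)CC[C@@](O)(C(C)C)[C@H]12 | intermediate
17 | 4β,6α-dihydroxy 9-ketone (C8 epimers) | O[C@H]1CC(C)C(=O)C[C@@]2(C)CC[C@@](O)(C(C)C)[C@H]12 | intermediate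
18 | 4β,6α-bis(trimethylsilyloxy) C8=C9 trimethylsilyl enol ether | C[Si](C)(C)O[C@H]1CC(C)=C(O[Si](C)(C)C)C[C@@]2(C)CC[C@@](O[Si](C)(C)C)(C(C)C)[C@H]12 | intermediate
19 | lithium C8=C9 enolate of the bis(trimethylsilyl) ether (not isolated) | [Li+].C[Si](C)(C)O[C@H]1CC(C)=C([O-])C[C@@]2(C)CC[C@@](O[Si](C)(C)C)(C(C)C)[C@H]12 | intermediate
20 | C8=C9 enol triflate, 4β,6α-bis(trimethylsilyl) ether | C[Si](C)(C)O[C@H]1CC(C)=C(OS(=O)(=O)C(F)(F)F)C[C@@]2(C)CC[C@@](O[Si](C)(C)C)(C(C)C)[C@H]12 | intermediate
21 | C8=C9 alkene, 4β,6α-bis(trimethylsilyl) ether (not isolated) | C[Si](C)(C)O[C@H]1CC(C)=CC[C@@]2(C)CC[C@@](O[Si](C)(C)C)(C(C)C)[C@H]12 | intermediate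
22 | alkene diol: trans-fused dauc-8-ene-4β,6α-diol (jaeschkeanadiol) | O[C@H]1CC(C)=CC[C@@]2(C)CC[C@@](O)(C(C)C)[C@H]12 | intermediate
23 | 8α,9α-epoxy-4β,6α-diol | O[C@H]2C[C@@]3(C)O[C@H]3C[C@@]3(C)CC[C@@](O)(C(C)C)[C@H]23 | intermediate
24 | 3,4-dimethoxybenzoyl chloride | COc1ccc(C(=O)Cl)cc1OC | starting material
25 | CNP0251065.1 | COc1ccc(C(=O)O[C@H]2C[C@@]3(C)O[C@H]3C[C@@]3(C)CC[C@@](O)(C(C)C)[C@H]23)cc1OC | target

## Step count and risks

Total step count: 16. Longest linear sequence: 16 steps (1 → 25); 6 and 24 are bought.

**Risk 1, step 9.** Ring closure may lose to intermolecular coupling and oligomerisation. Enolisation may stray to the neopentyl C10 position, whose coupling with C7 would close a five-membered ring instead. A mono-enolate may also add to the other ketone before the second deprotonation. Fallback with known chemistry, from 13 back to 15: bis-enolate 14 is made as before and silylated with iPr2SiCl2 to the cyclic diisopropylsilylene bis-enol ether F1. F1 is oxidised with (NH4)2Ce(NO3)6 (tetravalent cerium) and NaHCO3 in MeCN/EtCN at low temperature. One-electron oxidation of a silicon-tethered bis-enol ether is an established route to unsymmetrical 1,4-diketones; the tether holds C7 and C8 together, so the bond formation is unimolecular, and loss of silicon on work-up should give 15.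

**Risk 2, step 8.** The ring closure may show poor facial selectivity at the enone carbon C1, and the 1,5-diketone product may close further by aldol addition under the base. Fallback, from 4 (isolated after the phosphine reduction of step 2) back to 13, replacing substrate control by 1,3-chirality transfer:
- Piperidine/AcOH in warm toluene should effect the intramolecular aldol condensation through the aldehyde enamine to the cyclopentene carbaldehyde F2.
- Me2Zn with the appropriate enantiomer of the amino alcohol ligand 3-exo-morpholinoisoborneol adds methyl under reagent control to give the (R)-allylic alcohol F3.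
- Heating with 5-propanoyl Meldrum's acid gives the 3-oxopentanoate ester F4.
- Carroll rearrangement of its dianion (LiN(iPr)2, THF, −78 °C → reflux, then loss of CO2) should pass through the chair with the carbinol methyl equatorial. This delivers the 2-oxobutyl carbon to the face of C1 anti to the C4 oxygen and gives the ethylidene ketone F5.
- BH3·THF then NaBO3·4H2O hydroborates the ethylidene group (boron on the less hindered carbon) and reduces the ketone to the diol F6.
- Dess–Martin oxidation of both alcohols, followed by base equilibration of C5, gives 13.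

**Risk 3, step 12.** Enolisation may be poorly regioselective (toward C10 instead of C8), and the ketone may be trapped as its transannular hemiketal with the C6 hydroxyl. Fallback, from 16 back to 22, fixing the alkene position by conjugation instead of by enolate equilibrium:
- IBX in DMSO at 70 °C dehydrogenates the 1,4-diketone at the only position that has hydrogen on both carbons between the carbonyls, giving the ene-dione F7.
- Me4NBH(OAc)3 reduces the C6 carbonyl under direction of the C4 hydroxyl to the hydroxy enone F8.
- TsNHNH2 with catalytic acid gives the tosylhydrazone F9.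
- Catecholborane, then NaOAc·3H2O at reflux, reduces the unsaturated hydrazone with migration of the double bond to C8=C9 and delivery of hydrogen to C7, giving 22.

## Further compounds

F1 | step 9 | cyclic diisopropylsilylene bis-enol ether of 13 (silicon bridging the C6 and C9 enol oxygens) | C=C1O[Si](C(C)C)(C(C)C)OC(=CC)C[C@@]2(C)CC[C@@](O[Si](CC)(CC)CC)(C(C)C)[C@H]12
F2 | step 8 | (R)-5-isopropyl-2-methyl-5-(triethylsilyloxy)cyclopent-1-ene-1-carbaldehyde | CC1=C(C=O)[C@](O[Si](CC)(CC)CC)(C(C)C)CC1
F3 | step 8 | (R)-1-[5-isopropyl-2-methyl-5-(triethylsilyloxy)cyclopent-1-en-1-yl]ethanol | CC1=C([C@@H](C)O)[C@](O[Si](CC)(CC)CC)(C(C)C)CC1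
F4 | step 8 | 3-oxopentanoate ester of F3 | CCC(=O)CC(=O)O[C@H](C)C1=C(C)CC[C@@]1(O[Si](CC)(CC)CC)C(C)C
F5 | step 8 | ethylidene cyclopentane with C1 methyl and C1 2-oxobutyl, C4 isopropyl and triethylsilyloxy | CCC(=O)C[C@@]1(C)CC[C@@](O[Si](CC)(CC)CC)(C(C)C)C1=CC
F6 | step 8 | diol from hydroboration and ketone reduction of F5 (epimer mixture) | CCC(O)C[C@@]1(C)CC[C@@](O[Si](CC)(CC)CC)(C(C)C)C1C(C)O
F7 | step 12 | 4β-hydroxy C7=C8 ene-6,9-dione | O=C1C=C(C)C(=O)C[C@@]2(C)CC[C@@](O)(C(C)C)[C@H]12
F8 | step 12 | 4β,6α-dihydroxy C7=C8 en-9-one | O[C@H]1C=C(C)C(=O)C[C@@]2(C)CC[C@@](O)(C(C)C)[C@H]12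
F9 | step 12 | tosylhydrazone of F8 | Cc1ccc(cc1)S(=O)(=O)NN=C1C[C@@]2(C)CC[C@@](O)(C(C)C)[C@@H]2[C@@H](O)C=C1C
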